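**Plan**

1. Lignan numbering is used: ArCH2 = C7, CH = C8, CH2OH = C9, primed for the dihydrobenzofuran half. The first cut is C8–C8'. The open chain O–C9–C8–C8'–C9'–O between the guaiacyl ring and the dihydrobenzofuran is read as a γ,δ-unsaturated acid (C9 as CO2H, C9' as the inner carbon of a propenyl group). This is the retron of an Ireland–Claisen shift of an ester that tethers a dihydrocinnamic acid to a secondary allylic alcohol through a temporary C9(=O)–O–CH(CH3) link.
2. Further cuts: the ester C–O bond; the side-chain C=C (cross-metathesis of an allyl arene); the C2–C3 bond of the dihydrobenzofuran (carbenoid C–H insertion); the aryl–C(N2) bond; the ArCH2–O ether bond; the aryl C–I bond, back to eugenol.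
3. Forward: the dihydrobenzofuran is the only ring made (step 4). Its allyl group is extended to the chiral allylic alcohol, the halves are tethered as the ester and joined at C8–C8' by the [3,3] shift. Ozonolysis removes the two helper carbons via the trans-lactone; LiAlH4 and hydrogenolysis finish.
4. Stereochemistry: C2 of the dihydrobenzofuran comes from the chiral dirhodium catalyst, C3 from epimerisation to trans. C8' comes from 1,3-chirality transfer from (R)-but-3-en-2-ol through a chair transition state. C8 comes from the silyl ketene acetal geometry.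

Key step: step 10

Assumption: Rh2(R-PTTL)4 is taken to deliver the (2S) configuration at the ether carbon C2 of the dihydrobenzofuran; if the sense of induction proves opposite, Rh2(S-PTTL)4 is used with no other change.

**Route**

Step 1
Reactants: 1 eugenol (4-allyl-2-methoxyphenol)
Product: 2 4-allyl-2-iodo-6-methoxyphenol
Conditions: NIS (1.05 equiv), TsOH·H2O (10 mol %), MeCN, 0 °C to 23 °C, dark
Reagents that add atoms: N-iodosuccinimide, O=C1CCC(=O)N1I
Why: Electrophilic aromatic iodination; the phenol directs the iodonium equivalent to its only free ortho position, and the activated ring should react much faster than the isolated terminal alkene.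

Step 2
Reactants: 2 4-allyl-2-iodo-6-methoxyphenol; 3 [4-(benzyloxy)-3-methoxyphenyl]methanol
Product: 4 5-allyl-2-{[4-(benzyloxy)-3-methoxybenzyl]oxy}-1-iodo-3-methoxybenzene
Conditions: PPh3, DIAD, THF, 0 °C to 23 °C
Reagents that add atoms: none
Why: Mitsunobu etherification; the acidic ortho-iodophenol displaces the phosphonium-activated primary benzylic alcohol, so no separate benzylic halide is needed.

Step 3
Reactants: 4 aryl iodide; 5 ethyl diazoacetate
Product: 6 ethyl 2-(5-allyl-2-{[4-(benzyloxy)-3-methoxybenzyl]oxy}-3-methoxyphenyl)-2-diazoacetate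
Conditions: Pd(PPh3)4 (5 mol %), Ag2CO3 (0.5 equiv), Et3N (1.3 equiv), toluene, 23 °C
Reagents that add atoms: none
Why: Palladium-catalysed cross-coupling of an aryl iodide with the C–H bond of an acceptor diazo ester, with the diazo group retained; at 23 °C the allyl group should not undergo Heck-type reaction.

Step 4
Reactants: 6 aryl diazoacetate
Product: 8 ethyl (2S,3S)-5-allyl-2-[4-(benzyloxy)-3-methoxyphenyl]-7-methoxy-2,3-dihydrobenzofuran-3-carboxylate (trans), via cis ester 7 (not isolated)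
Conditions: Rh2(R-PTTL)4 (1 mol %; PTTL = N-phthaloyl-tert-leucinate, a tetracarboxylate of divalent rhodium), toluene, −60 °C, slow addition of 6 at high dilution; concentrate; NaOEt (0.3 equiv), EtOH, 23 °C
Reagents that add atoms: none
Why: Intramolecular C–H insertion of the donor/acceptor rhodium carbenoid into the ether methylene closes the five-membered ring (C2–C3 bond) as the cis isomer with the chiral carboxylate ligands setting C2, and catalytic ethoxide then epimerises only C3 (α to the ester) to the more stable trans ester, ring opening being the reverse of a disfavoured 5-endo-trig closure.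

Step 5
Reactants: 8 trans ester
Product: 9 {(2S,3R)-5-allyl-2-[4-(benzyloxy)-3-methoxyphenyl]-7-methoxy-2,3-dihydrobenzofuran-3-yl}methanol
Conditions: LiAlH4, THF, −20 °C to 0 °C
Reagents that add atoms: none
Why: Hydride reduction of the ester to the primary alcohol at low temperature should be faster than enolisation, so C2 and C3 are retained.

Step 6
Reactants: 9 primary alcohol
Product: 10 {(2S,3R)-5-allyl-2-[4-(benzyloxy)-3-methoxyphenyl]-7-methoxy-2,3-dihydrobenzofuran-3-yl}methyl pivalate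
Conditions: PivCl, Et3N, DMAP (cat.), CH2Cl2, 0 °C to 23 °C
Reagents that add atoms: pivaloyl chloride, CC(C)(C)C(Cl)=O
Why: Acylation of the primary alcohol; the pivalate has no α-hydrogen, should survive the later amide base, and is removed without an extra step in step 12.

Step 7
Reactants: 10 allyl arene pivalate; 11 (R)-but-3-en-2-ol (4 equiv)
Product: 12 {(2S,3R)-2-[4-(benzyloxy)-3-methoxyphenyl]-5-[(2E,4R)-4-hydroxypent-2-en-1-yl]-7-methoxy-2,3-dihydrobenzofuran-3-yl}methyl pivalate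
Conditions: second-generation Hoveyda–Grubbs catalyst RuCl2(SIMes)(=CH-C6H4-2-OiPr) (5 mol %), 1,4-benzoquinone (10 mol %), CH2Cl2, 40 °C
Reagents that add atoms: none
Why: Olefin cross-metathesis of the terminal allyl arene with an excess of the allylic alcohol should give the (E)-alkene under thermodynamic control without touching the carbinol centre, benzoquinone suppressing migration of the allyl double bond into conjugation.

Step 8
Reactants: 13 3-(4-hydroxy-3-methoxyphenyl)propanoic acid (dihydroferulic acid)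
Product: 15 3-[4-(benzyloxy)-3-methoxyphenyl]propanoic acid, via benzyl ester 14 (not isolated)
Conditions: BnBr (2.3 equiv), K2CO3, DMF, 23 °C; then LiOH, THF/MeOH/H2O, 40 °C; HCl work-up
Reagents that add atoms: benzyl bromide, BrCc1ccccc1; water (as LiOH/H2O), O
Why: Williamson O-benzylation of phenol and carboxylate followed by saponification of the benzyl ester leaves the phenol protected and the acid free.

Step 9
Reactants: 12 (R,E)-allylic alcohol; 15 3-[4-(benzyloxy)-3-methoxyphenyl]propanoic acid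
Product: 16 (2R,3E)-5-{(2S,3R)-2-[4-(benzyloxy)-3-methoxyphenyl]-7-methoxy-3-[(pivaloyloxy)methyl]-2,3-dihydrobenzofuran-5-yl}pent-3-en-2-yl 3-[4-(benzyloxy)-3-methoxyphenyl]propanoate
Conditions: DCC, DMAP (cat.), CH2Cl2, 0 °C to 23 °C
Reagents that add atoms: none
Why: Steglich esterification joins the two halves through the ester tether with retention at the carbinol carbon, since only the acyl C–O bond is formed.

Step 10
Reactants: 16 allylic ester
Product: 20 (2R,3S,4E)-2-[4-(benzyloxy)-3-methoxybenzyl]-3-({(2S,3R)-2-[4-(benzyloxy)-3-methoxyphenyl]-7-methoxy-3-[(pivaloyloxy)methyl]-2,3-dihydrobenzofuran-5-yl}methyl)hex-4-enoic acid, via lithium enolate 17 (not isolated), via silyl ketene acetal 18 (not isolated), via trimethylsilyl ester 19 (not isolated)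
Conditions: LiN(iPr)2 (1.2 equiv), THF/DMPU (3:1), −78 °C; Me3SiCl (1.5 equiv), −78 °C; then 23 °C to 40 °C; 1 M HCl work-up
Reagents that add atoms: none
Why: LiN(iPr)2 in THF/DMPU deprotonates the only enolisable ester (the pivalate has no α-hydrogen) through an open transition state to the enolate with the ArCH2 group cis to O–Li (17), silylation gives the (Z)-silyl ketene acetal 18, and on warming a concerted suprafacial [3,3]-sigmatropic shift breaks the C9–O–CH tether and forms C8–C8', giving silyl ester 19 and, after hydrolysis, acid 20. The closest known reaction type is the Ireland–Claisen rearrangement of (E)-configured secondary allylic esters with 1,3-chirality transfer. No ring is closed; the six-membered array exists only in the chair transition state. C8' is controlled by the (R)-carbinol: with its methyl group equatorial in the chair, the new bond forms on the alkene face from which the oxygen leaves, which fixes the (R) configuration required at C8' of the target and the (E)-propenyl group; C8 is controlled by the ketene acetal geometry, the (Z)-acetal with the (E)-alkene giving the syn array that becomes (8R,8'R). The step needs control of ketene acetal geometry (sought with the dipolar cosolvent), chair over boat (expected for an acyclic substrate), equatorial over axial methyl (1,3-strain), and enolisation at C8 only, which the much higher acidity of the ester α-CH2 over the benzylic positions should secure.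

Step 11
Reactants: 20 γ,δ-unsaturated acid
Product: 23 (3R,4R)-3-[4-(benzyloxy)-3-methoxybenzyl]-4-({(2S,3R)-2-[4-(benzyloxy)-3-methoxyphenyl]-7-methoxy-3-[(pivaloyloxy)methyl]-2,3-dihydrobenzofuran-5-yl}methyl)dihydrofuran-2(3H)-one (trans-lactone), via ozonide 21 (not isolated), via hydroxy acid 22 (not isolated)
Conditions: O3, CH2Cl2, −78 °C (Sudan Red 7B end point); NaBH4, MeOH, −78 °C to 0 °C; then 1 M HCl, 23 °C
Reagents that add atoms: ozone, [O-][O+]=O
Why: Ozonolysis of the only alkene with borohydride work-up removes the two helper carbons and gives the γ-hydroxy acid, which lactonises on acidification; the aldehyde level at C9' is passed cold and in reducing medium so C8' should not epimerise, and the trans-lactone is also the thermodynamic isomer.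

Step 12
Reactants: 23 trans-lactone
Product: 24 (2R,3R)-2-[4-(benzyloxy)-3-methoxybenzyl]-3-({(2S,3R)-2-[4-(benzyloxy)-3-methoxyphenyl]-3-(hydroxymethyl)-7-methoxy-2,3-dihydrobenzofuran-5-yl}methyl)butane-1,4-diol
Conditions: LiAlH4, THF, 0 °C to 23 °C
Reagents that add atoms: none
Why: LiAlH4 reduces the lactone to the 1,4-diol and cleaves the pivalate in the same operation, reduction of the lactone carbonyl being faster than enolisation at C8.

Step 13
Reactants: 24 bis(benzyl ether) triol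
Product: 25 (2R,3R)-2-(4-hydroxy-3-methoxybenzyl)-3-{[(2S,3R)-2-(4-hydroxy-3-methoxyphenyl)-3-(hydroxymethyl)-7-methoxy-2,3-dihydrobenzofuran-5-yl]methyl}butane-1,4-diol (CNP0256425.1)
Conditions: H2 (1 atm), 10% Pd/C, EtOAc/MeOH, 23 °C, stopped on consumption of 24
Reagents that add atoms: none
Why: Hydrogenolysis of the two aryl benzyl ethers, which should be cleaved much faster than the cyclic benzylic ether O1–C2, so the dihydrobenzofuran is kept if the reaction is stopped in time.

**Compound list**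

1 | eugenol (4-allyl-2-methoxyphenol) | C=CCc1ccc(O)c(OC)c1 | starting material
2 | 4-allyl-2-iodo-6-methoxyphenol | C=CCc1cc(I)c(O)c(OC)c1 | intermediate
3 | [4-(benzyloxy)-3-methoxyphenyl]methanol | OCc1ccc(OCc2ccccc2)c(OC)c1 | starting material
4 | 5-allyl-2-{[4-(benzyloxy)-3-methoxybenzyl]oxy}-1-iodo-3-methoxybenzene | C=CCc1cc(I)c(OCc2ccc(OCc3ccccc3)c(OC)c2)c(OC)c1 | intermediate
5 | ethyl diazoacetate | CCOC(=O)C=[N+]=[N-] | starting material
6 | ethyl 2-(5-allyl-2-{[4-(benzyloxy)-3-methoxybenzyl]oxy}-3-methoxyphenyl)-2-diazoacetate | C=CCc1cc(C(=[N+]=[N-])C(=O)OCC)c(OCc2ccc(OCc3ccccc3)c(OC)c2)c(OC)c1 | intermediate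
7 | ethyl (2S,3R)-5-allyl-2-[4-(benzyloxy)-3-methoxyphenyl]-7-methoxy-2,3-dihydrobenzofuran-3-carboxylate (cis; not isolated) | C=CCc1cc(OC)c2c(c1)[C@@H](C(=O)OCC)[C@@H](c1ccc(OCc3ccccc3)c(OC)c1)O2 | intermediate
8 | ethyl (2S,3S)-5-allyl-2-[4-(benzyloxy)-3-methoxyphenyl]-7-methoxy-2,3-dihydrobenzofuran-3-carboxylate (trans) | C=CCc1cc(OC)c2c(c1)[C@H](C(=O)OCC)[C@@H](c1ccc(OCc3ccccc3)c(OC)c1)O2 | intermediate
9 | {(2S,3R)-5-allyl-2-[4-(benzyloxy)-3-methoxyphenyl]-7-methoxy-2,3-dihydrobenzofuran-3-yl}methanol | C=CCc1cc(OC)c2c(c1)[C@H](CO)[C@@H](c1ccc(OCc3ccccc3)c(OC)c1)O2 | intermediate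
10 | {(2S,3R)-5-allyl-2-[4-(benzyloxy)-3-methoxyphenyl]-7-methoxy-2,3-dihydrobenzofuran-3-yl}methyl pivalate | C=CCc1cc(OC)c2c(c1)[C@H](COC(=O)C(C)(C)C)[C@@H](c1ccc(OCc3ccccc3)c(OC)c1)O2 | intermediate
11 | (R)-but-3-en-2-ol | C=C[C@@H](C)O | starting material
12 | {(2S,3R)-2-[4-(benzyloxy)-3-methoxyphenyl]-5-[(2E,4R)-4-hydroxypent-2-en-1-yl]-7-methoxy-2,3-dihydrobenzofuran-3-yl}methyl pivalate | C[C@@H](O)/C=C/Cc1cc(OC)c2c(c1)[C@H](COC(=O)C(C)(C)C)[C@@H](c1ccc(OCc3ccccc3)c(OC)c1)O2 | intermediate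
13 | 3-(4-hydroxy-3-methoxyphenyl)propanoic acid | COc1cc(CCC(=O)O)ccc1O | starting material
14 | benzyl 3-[4-(benzyloxy)-3-methoxyphenyl]propanoate (not isolated) | COc1cc(CCC(=O)OCc2ccccc2)ccc1OCc1ccccc1 | intermediate
15 | 3-[4-(benzyloxy)-3-methoxyphenyl]propanoic acid | COc1cc(CCC(=O)O)ccc1OCc1ccccc1 | intermediate
16 | (2R,3E)-5-{(2S,3R)-2-[4-(benzyloxy)-3-methoxyphenyl]-7-methoxy-3-[(pivaloyloxy)methyl]-2,3-dihydrobenzofuran-5-yl}pent-3-en-2-yl 3-[4-(benzyloxy)-3-methoxyphenyl]propanoate | COc1cc(CCC(=O)O[C@H](C)/C=C/Cc2cc(OC)c3c(c2)[C@H](COC(=O)C(C)(C)C)[C@@H](c2ccc(OCc4ccccc4)c(OC)c2)O3)ccc1OCc1ccccc1 | intermediate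
17 | lithium enolate of 16, ArCH2 cis to O–Li (not isolated) | COc1cc(C/C=C(\[O-])O[C@H](C)/C=C/Cc2cc(OC)c3c(c2)[C@H](COC(=O)C(C)(C)C)[C@@H](c2ccc(OCc4ccccc4)c(OC)c2)O3)ccc1OCc1ccccc1.[Li+] | intermediate
18 | (Z)-trimethylsilyl ketene acetal of 16, ArCH2 cis to OSiMe3 (not isolated) | COc1cc(C/C=C(\O[Si](C)(C)C)O[C@H](C)/C=C/Cc2cc(OC)c3c(c2)[C@H](COC(=O)C(C)(C)C)[C@@H](c2ccc(OCc4ccccc4)c(OC)c2)O3)ccc1OCc1ccccc1 | intermediate
19 | trimethylsilyl ester of acid 20, (2R,3S,4E) (not isolated) | COc1cc(C[C@@H](C(=O)O[Si](C)(C)C)[C@H](/C=C/C)Cc2cc(OC)c3c(c2)[C@H](COC(=O)C(C)(C)C)[C@@H](c2ccc(OCc4ccccc4)c(OC)c2)O3)ccc1OCc1ccccc1 | intermediate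
20 | (2R,3S,4E)-2-[4-(benzyloxy)-3-methoxybenzyl]-3-({(2S,3R)-2-[4-(benzyloxy)-3-methoxyphenyl]-7-methoxy-3-[(pivaloyloxy)methyl]-2,3-dihydrobenzofuran-5-yl}methyl)hex-4-enoic acid | COc1cc(C[C@@H](C(=O)O)[C@H](/C=C/C)Cc2cc(OC)c3c(c2)[C@H](COC(=O)C(C)(C)C)[C@@H](c2ccc(OCc4ccccc4)c(OC)c2)O3)ccc1OCc1ccccc1 | intermediate
21 | ozonide (5-methyl-1,2,4-trioxolan-3-yl compound) of acid 20, mixture at the two ring carbons (not isolated) | COc1cc(C[C@@H](C(=O)O)[C@H](C2OOC(C)O2)Cc2cc(OC)c3c(c2)[C@H](COC(=O)C(C)(C)C)[C@@H](c2ccc(OCc4ccccc4)c(OC)c2)O3)ccc1OCc1ccccc1 | intermediate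
22 | (2R,3R)-2-[4-(benzyloxy)-3-methoxybenzyl]-4-{(2S,3R)-2-[4-(benzyloxy)-3-methoxyphenyl]-7-methoxy-3-[(pivaloyloxy)methyl]-2,3-dihydrobenzofuran-5-yl}-3-(hydroxymethyl)butanoic acid (not isolated) | COc1cc(C[C@@H](C(=O)O)[C@H](CO)Cc2cc(OC)c3c(c2)[C@H](COC(=O)C(C)(C)C)[C@@H](c2ccc(OCc4ccccc4)c(OC)c2)O3)ccc1OCc1ccccc1 | intermediate
23 | (3R,4R)-3-[4-(benzyloxy)-3-methoxybenzyl]-4-({(2S,3R)-2-[4-(benzyloxy)-3-methoxyphenyl]-7-methoxy-3-[(pivaloyloxy)methyl]-2,3-dihydrobenzofuran-5-yl}methyl)dihydrofuran-2(3H)-one | COc1cc(C[C@H]2C(=O)OC[C@@H]2Cc2cc(OC)c3c(c2)[C@H](COC(=O)C(C)(C)C)[C@@H](c2ccc(OCc4ccccc4)c(OC)c2)O3)ccc1OCc1ccccc1 | intermediate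
24 | (2R,3R)-2-[4-(benzyloxy)-3-methoxybenzyl]-3-({(2S,3R)-2-[4-(benzyloxy)-3-methoxyphenyl]-3-(hydroxymethyl)-7-methoxy-2,3-dihydrobenzofuran-5-yl}methyl)butane-1,4-diol | COc1cc(C[C@@H](CO)[C@H](CO)Cc2cc(OC)c3c(c2)[C@H](CO)[C@@H](c2ccc(OCc4ccccc4)c(OC)c2)O3)ccc1OCc1ccccc1 | intermediate
25 | (2R,3R)-2-(4-hydroxy-3-methoxybenzyl)-3-{[(2S,3R)-2-(4-hydroxy-3-methoxyphenyl)-3-(hydroxymethyl)-7-methoxy-2,3-dihydrobenzofuran-5-yl]methyl}butane-1,4-diol | COc1cc(C[C@@H](CO)[C@H](CO)Cc2cc(OC)c3c(c2)[C@H](CO)[C@@H](c2ccc(O)c(OC)c2)O3)ccc1O | target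

**Step count and risks**

Total step count: 13. Longest linear sequence: 12 steps (steps 1–7 and 9–13, from eugenol); step 8 is a one-step side branch.

The three steps most likely to fail:

Step 4. The enantiofacial selection in the C–H insertion may be insufficient or of the opposite sense. Intermolecular cyclopropanation of the allyl group may also compete with the intramolecular insertion; high dilution and slow addition counter this. The fallback replaces catalytic asymmetric induction by a resolution; it sets out from 6 and comes back at 9. Compound 6 is decomposed with achiral Rh2(OAc)4 (CH2Cl2, 23 °C) to the racemic cis ester F1, which NaOEt in EtOH equilibrates to the racemic trans ester F2. Saponification (LiOH, THF/H2O) gives the racemic trans acid F3. This is coupled (DCC, DMAP, CH2Cl2) with (S)-4-benzyloxazolidin-2-one to two diastereomeric imides, the (2S,3S)-acyl imide F4 and the (2R,3R)-acyl imide F5, which should be separable by chromatography or crystallisation. LiBH4 (THF with a little water, 0 °C) then cleaves F4 reductively to 9.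

Step 10. Control of the ketene acetal geometry may be incomplete, which would erode the configuration at C8; the transfer to C8' does not depend on it. The fallback sets C8 by thermodynamic control instead; it sets out from 16 and comes back at 23. Enolisation under the kinetic conditions without cosolvent (LiN(iPr)2, THF, −78 °C) should give the lithium enolate of opposite geometry F6 and, with Me3SiCl, the (E)-silyl ketene acetal F7. The same chair shift gives the silyl ester F8 and, after hydrolysis, the (2S,3S)-acid F9, which has the required C8' and the opposite C8 configuration. Ozonolysis, reduction and acidification as in step 11 lead through the ozonide F10 and the hydroxy acid F11 to the cis-lactone F12. Catalytic KOtBu in tBuOH/THF (23 °C) then epimerises the lactone α-carbon to the more stable trans-lactone 23; any mixture of 23 and F12 converges in the same way.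

Step 3. Oxidative addition and coupling at the ortho-alkoxy aryl iodide may be slow, so that the diazo ester dimerises or decomposes, or the allyl group undergoes Heck-type reaction. The fallback builds the diazo ester in two known operations; it sets out from 4 and comes back at 6. Negishi-type coupling of 4 with the Reformatsky reagent BrZnCH2CO2Et (Pd(PtBu3)2, THF, 23 °C) gives the aryl acetate F13. Regitz diazo transfer (4-acetamidobenzenesulfonyl azide, DBU, MeCN, 0 °C) converts it into 6.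

**Further compounds**

F1 | step 4 | racemic ethyl cis-5-allyl-2-[4-(benzyloxy)-3-methoxyphenyl]-7-methoxy-2,3-dihydrobenzofuran-3-carboxylate (both enantiomers shown) | C=CCc1cc(OC)c2c(c1)[C@@H](C(=O)OCC)[C@@H](c1ccc(OCc3ccccc3)c(OC)c1)O2.C=CCc1cc(OC)c2c(c1)[C@H](C(=O)OCC)[C@H](c1ccc(OCc3ccccc3)c(OC)c1)O2
F2 | step 4 | racemic ethyl trans-5-allyl-2-[4-(benzyloxy)-3-methoxyphenyl]-7-methoxy-2,3-dihydrobenzofuran-3-carboxylate (both enantiomers shown) | C=CCc1cc(OC)c2c(c1)[C@H](C(=O)OCC)[C@@H](c1ccc(OCc3ccccc3)c(OC)c1)O2.C=CCc1cc(OC)c2c(c1)[C@@H](C(=O)OCC)[C@H](c1ccc(OCc3ccccc3)c(OC)c1)O2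
F3 | step 4 | racemic trans-5-allyl-2-[4-(benzyloxy)-3-methoxyphenyl]-7-methoxy-2,3-dihydrobenzofuran-3-carboxylic acid (both enantiomers shown) | C=CCc1cc(OC)c2c(c1)[C@H](C(=O)O)[C@@H](c1ccc(OCc3ccccc3)c(OC)c1)O2.C=CCc1cc(OC)c2c(c1)[C@@H](C(=O)O)[C@H](c1ccc(OCc3ccccc3)c(OC)c1)O2
F4 | step 4 | (S)-3-{(2S,3S)-5-allyl-2-[4-(benzyloxy)-3-methoxyphenyl]-7-methoxy-2,3-dihydrobenzofuran-3-carbonyl}-4-benzyloxazolidin-2-one | C=CCc1cc(OC)c2c(c1)[C@H](C(=O)N1C(=O)OC[C@@H]1Cc1ccccc1)[C@@H](c1ccc(OCc3ccccc3)c(OC)c1)O2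
F5 | step 4 | (S)-3-{(2R,3R)-5-allyl-2-[4-(benzyloxy)-3-methoxyphenyl]-7-methoxy-2,3-dihydrobenzofuran-3-carbonyl}-4-benzyloxazolidin-2-one | C=CCc1cc(OC)c2c(c1)[C@@H](C(=O)N1C(=O)OC[C@@H]1Cc1ccccc1)[C@H](c1ccc(OCc3ccccc3)c(OC)c1)O2
F6 | step 10 | lithium enolate of 16, ArCH2 trans to O–Li | COc1cc(C/C=C(/[O-])O[C@H](C)/C=C/Cc2cc(OC)c3c(c2)[C@H](COC(=O)C(C)(C)C)[C@@H](c2ccc(OCc4ccccc4)c(OC)c2)O3)ccc1OCc1ccccc1.[Li+]
F7 | step 10 | (E)-trimethylsilyl ketene acetal of 16, ArCH2 trans to OSiMe3 | COc1cc(C/C=C(/O[Si](C)(C)C)O[C@H](C)/C=C/Cc2cc(OC)c3c(c2)[C@H](COC(=O)C(C)(C)C)[C@@H](c2ccc(OCc4ccccc4)c(OC)c2)O3)ccc1OCc1ccccc1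
F8 | step 10 | trimethylsilyl ester of the (2S,3S,4E)-acid F9 | COc1cc(C[C@H](C(=O)O[Si](C)(C)C)[C@H](/C=C/C)Cc2cc(OC)c3c(c2)[C@H](COC(=O)C(C)(C)C)[C@@H](c2ccc(OCc4ccccc4)c(OC)c2)O3)ccc1OCc1ccccc1
F9 | step 10 | (2S,3S,4E)-2-[4-(benzyloxy)-3-methoxybenzyl]-3-({(2S,3R)-2-[4-(benzyloxy)-3-methoxyphenyl]-7-methoxy-3-[(pivaloyloxy)methyl]-2,3-dihydrobenzofuran-5-yl}methyl)hex-4-enoic acid | COc1cc(C[C@H](C(=O)O)[C@H](/C=C/C)Cc2cc(OC)c3c(c2)[C@H](COC(=O)C(C)(C)C)[C@@H](c2ccc(OCc4ccccc4)c(OC)c2)O3)ccc1OCc1ccccc1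
F10 | step 10 | ozonide (5-methyl-1,2,4-trioxolan-3-yl compound) of acid F9 | COc1cc(C[C@H](C(=O)O)[C@H](C2OOC(C)O2)Cc2cc(OC)c3c(c2)[C@H](COC(=O)C(C)(C)C)[C@@H](c2ccc(OCc4ccccc4)c(OC)c2)O3)ccc1OCc1ccccc1
F11 | step 10 | (2S,3R)-2-[4-(benzyloxy)-3-methoxybenzyl]-4-{(2S,3R)-2-[4-(benzyloxy)-3-methoxyphenyl]-7-methoxy-3-[(pivaloyloxy)methyl]-2,3-dihydrobenzofuran-5-yl}-3-(hydroxymethyl)butanoic acid | COc1cc(C[C@H](C(=O)O)[C@H](CO)Cc2cc(OC)c3c(c2)[C@H](COC(=O)C(C)(C)C)[C@@H](c2ccc(OCc4ccccc4)c(OC)c2)O3)ccc1OCc1ccccc1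
F12 | step 10 | (3S,4R)-3-[4-(benzyloxy)-3-methoxybenzyl]-4-({(2S,3R)-2-[4-(benzyloxy)-3-methoxyphenyl]-7-methoxy-3-[(pivaloyloxy)methyl]-2,3-dihydrobenzofuran-5-yl}methyl)dihydrofuran-2(3H)-one (cis-lactone) | COc1cc(C[C@@H]2C(=O)OC[C@@H]2Cc2cc(OC)c3c(c2)[C@H](COC(=O)C(C)(C)C)[C@@H](c2ccc(OCc4ccccc4)c(OC)c2)O3)ccc1OCc1ccccc1
F13 | step 3 | ethyl 2-(5-allyl-2-{[4-(benzyloxy)-3-methoxybenzyl]oxy}-3-methoxyphenyl)acetate | C=CCc1cc(CC(=O)OCC)c(OCc2ccc(OCc3ccccc3)c(OC)c2)c(OC)c1
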